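Maple, the flask on the bench, is the flask asked about, and I leave this note beside it.

| flask | starting material | partner A | solid reagent | remark | time |
|---|---|---|---|---|---|
| maple | 1 M | 2 M | 2 M | the very flask that is asked about, followed so far |  |
| flask | 1.0 M | 2.00 M | 2.00 M |  | 10 h |

- maple (time / min: open intermediate / %, target / %): 6.00: 0.3, 0; 20.0: 3.0, 0.4; 30.0: 4.7, 0.6; 50.0: 7.3, 4.1; 80.0: 7.1, 14.5

(scatter of a reading: 0.3 percentage points)

- as a solid, counted per litre of solution: solid reagent
- at the start none of the solid reagent is in solution

* the moment within 10 h at which there is most open intermediate
* the amount of open intermediate, in percent of the starting material charged, at that time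
* the first time at which open intermediate reaches 4.0%, in the same percent

I take open intermediate and target together to count what has left the starting material, so the fraction left follows from each reading. I carry the exposure, minus the logarithm of that fraction, and its slope between 30.0 min and 80.0 min, the exposure rate 0.227 h⁻¹. This treats the loss as pseudo-first-order, which integrates to an exponential in the time past a lag, read here as 15.6 min.

Leave the flask alone through that lag: none of the solid reagent is in solution at the start, and the quiet first readings belong to the run. Should the exposure rate hold to 10 h, my reckoning leaves 11.0% of the starting material. Watch that fraction.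

The forecast reads that “the feed is roughly steady” and puts the top of open intermediate at 7.9% near 1.07 h, with 4.0% reached at 0.43 h.

The flask gives 8.02% at 1.00 h, and 4.0% at 0.418 h, inside the forecast's ranges.

    starting material + partner B → open intermediate (k = 1.58 × 10⁻⁴ L mol⁻¹ s⁻¹)
    solid reagent ⇌ partner B, rate k2*(cs2 - [partner B]) while solid is left; crystals form when [partner B] > cs2 (solubility = 1.00 M, k = 3.84 × 10⁻⁴ s⁻¹)
    partner B + partner A → second intermediate (k = 2.28 × 10⁻⁴ L mol⁻¹ s⁻¹)
    open intermediate + second intermediate → target (k = 0.00192 L mol⁻¹ s⁻¹)

In the flask at 1.02 h, open intermediate is made at 0.983 of the rate at which it is used up, each step taken net, just past its top, and by 2.00 h the dissolving of the solid reagent has 87% of its turnover up to 10 h behind it. At 10 h the solid reagent, the limiting reagent, stands at 0%, and 42% of the starting material is left, more than my 11.0%, so the exposure ends at 0.860, worth 3.79 h at the exposure rate. The neighbour flask with 1.7 M of starting material keeps 53%, worth 2.80 h.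

(Readings and results come from a simulation for substances that don't exist; the scatter is artificial.)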